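The terpene ring (C1 carbinol carbon, C2 bearing the acylphloroglucinol ring, C4 bearing isopropenyl) is chiral only because C2 differs from C6; the parent 4-isopropenylcyclohexanone is achiral. C2 is therefore excised: the ring is traced to the silyl enol ether of 3-isopropenylcyclopentanone, whose C1=C3 double bond is fixed by asymmetric conjugate addition. Dibromocarbene insertion into that bond enlarges the five-membered ring to the six-membered one and places C2, already carrying bromine, between C1 and C3 only. Hydride addition then gives an α-bromoketone that C-alkylates phlorisobutyrophenone (C2–aryl bond). Dearomatising bis-prenylation and equatorial methyl addition at C1 complete the target.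

Key step: step 2

Assumption: the enolised β-triketone unit is drawn throughout as the tautomer of the target SMILES; its other tautomers are the same compound.

Step 1
Reactants: 1 cyclopent-2-en-1-one; 2 prop-1-en-2-ylmagnesium bromide
Product: 4 (S)-trimethyl{[3-(prop-1-en-2-yl)cyclopent-1-en-1-yl]oxy}silane, via bromomagnesium enolate 3 (not isolated)
Conditions: CuBr·SMe2 (5 mol %), TADDOL-derived phosphine–phosphite ligand (enantiomer that gives S), 2-MeTHF, −78 °C; then Me3SiCl, Et3N, −78 °C to rt
Reagents that add atoms: chlorotrimethylsilane, C[Si](C)(C)Cl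
Why: Copper-catalysed asymmetric conjugate addition of a Grignard reagent: the chiral monovalent-copper complex selects the enone face and so sets C4 as S, and O-silylation of enolate 3 freezes the double bond between the carbonyl carbon C1 and C3, the carbon next to C4.

Step 2
Reactants: 4 (S)-trimethyl{[3-(prop-1-en-2-yl)cyclopent-1-en-1-yl]oxy}silane
Product: 6 (S)-2-bromo-4-(prop-1-en-2-yl)cyclohex-2-en-1-one, via dibromocyclopropane 5 (not isolated)
Conditions: CHBr3 (1.1 equiv), KOt-Bu (1.2 equiv), pentane, −30 to 0 °C; then toluene, 80 °C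
Reagents that add atoms: bromoform, BrC(Br)Br
Why: Dibromocarbene, made from bromoform and KOt-Bu, adds in a concerted [2+1] cheletropic step to the electron-rich C1=C3 bond of the five-membered ring, on the face away from the isopropenyl group, to close the cyclopropane of 5; on warming the endo bromide leaves while the shared C1–C3 bond opens in a disrotatory cyclopropyl-to-allyl electrocyclic process pushed by the silyloxy oxygen, and bromide takes the silyl group to leave enone 6. The closest known reaction type is the dihalocarbene ring expansion of cyclic silyl enol ethers to 2-halocycloalk-2-enones. The only ring closed is the transient three-membered one, by cycloaddition, and the six-membered ring arises when the bond common to the three- and five-membered rings breaks. No new stereocentre survives: both bridgeheads end as sp2 carbons, and C4, set in step 1, is never touched. The step needs site selectivity (insertion between C1 and C3, not C1 and C6), secured by the enol ether position; chemoselectivity over the 1,1-disubstituted isopropenyl alkene, secured by the oxygen-raised nucleophilicity of the enol ether and by keeping the carbene close to one equivalent; and cleavage of the internal rather than an external cyclopropane bond, enforced by orbital symmetry because the bond opposite the carbon that loses bromide must open.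

Step 3
Reactants: 6 (S)-2-bromo-4-(prop-1-en-2-yl)cyclohex-2-en-1-one; 7 2-methyl-1-(2,4,6-trihydroxyphenyl)propan-1-one (phlorisobutyrophenone)
Product: 10 (2R,4S)-2-[2,4,6-trihydroxy-3-(2-methylpropanoyl)phenyl]-4-(prop-1-en-2-yl)cyclohexan-1-one, via potassium bromoenolate 8 (not isolated), via bromoketone 9 (not isolated)
Conditions: K[HB(s-Bu)3] (1.0 equiv), THF, −78 °C; then 7 in MeOH, −78 °C to rt; pH 7 buffer work-up
Reagents that add atoms: none
Why: 1,4-Hydride delivery from the bulky borohydride gives bromoenolate 8 with its double bond still marking C2, phenol 7 protonates it to bromoketone 9, and the weakly basic phloroglucinolate so formed displaces bromide through carbon in the protic medium (SN2 C-alkylation of an ambident phenolate by an α-halo ketone), after which the epimerisable C2 settles with the aryl group equatorial and cis to the C4 isopropenyl group (2R).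

Step 4
Reactants: 10 (2R,4S)-2-[2,4,6-trihydroxy-3-(2-methylpropanoyl)phenyl]-4-(prop-1-en-2-yl)cyclohexan-1-one; 11 1-bromo-3-methylbut-2-ene (prenyl bromide)
Product: 13 3,5-dihydroxy-2-(2-methylpropanoyl)-6,6-bis(3-methylbut-2-enyl)-4-[(1R,5S)-2-oxo-5-(prop-1-en-2-yl)cyclohexyl]cyclohexa-2,4-dien-1-one, via monoprenyl phenol 12 (not isolated)
Conditions: 11 (2.2 equiv), KOH, H2O/MeOH, 0 °C
Reagents that add atoms: none
Why: C-prenylation of a phloroglucinolate as in lupulone-type syntheses: the first prenyl group enters the only free aromatic carbon and the second enters the same carbon with dearomatisation because the other nucleophilic ring carbon is shielded by the secondary cyclohexyl group, while the basic medium keeps C2 at its equatorial equilibrium configuration.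

Step 5
Reactants: 13 3,5-dihydroxy-2-(2-methylpropanoyl)-6,6-bis(3-methylbut-2-enyl)-4-[(1R,5S)-2-oxo-5-(prop-1-en-2-yl)cyclohexyl]cyclohexa-2,4-dien-1-one
Product: 14 3,5-dihydroxy-4-[(1R,2R,5S)-2-hydroxy-2-methyl-5-(prop-1-en-2-yl)cyclohexyl]-2-(2-methylpropanoyl)-6,6-bis(3-methylbut-2-enyl)cyclohexa-2,4-dien-1-one (target)
Conditions: anhydrous CeCl3, MeMgBr (5 equiv each), THF, −78 to 0 °C; pH 6 buffer work-up
Reagents that add atoms: methylmagnesium bromide, C[Mg]Br
Why: Organocerium 1,2-addition: the first equivalents turn the enolised triketone into an unreactive dianion, and the methyl nucleophile then attacks the cyclohexanone, in the chair with both ring substituents equatorial, from the equatorial side, which puts methyl equatorial and hydroxyl axial, cis to the C2 substituent and to isopropenyl (carbinol carbon R).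

Compound list
1 | cyclopent-2-en-1-one | O=C1C=CCC1 | starting material
2 | prop-1-en-2-ylmagnesium bromide | C=C(C)[Mg]Br | starting material
3 | bromomagnesium (S)-3-(prop-1-en-2-yl)cyclopent-1-en-1-olate | C=C(C)[C@H]1CCC(O[Mg]Br)=C1 | intermediate
4 | (S)-trimethyl{[3-(prop-1-en-2-yl)cyclopent-1-en-1-yl]oxy}silane | C=C(C)[C@H]1CCC(O[Si](C)(C)C)=C1 | intermediate
5 | 6,6-dibromo-4-(prop-1-en-2-yl)-1-(trimethylsilyloxy)bicyclo[3.1.0]hexane, CBr2 bridge anti to isopropenyl | C=C(C)[C@H]1CC[C@]2(O[Si](C)(C)C)C(Br)(Br)[C@H]12 | intermediate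
6 | (S)-2-bromo-4-(prop-1-en-2-yl)cyclohex-2-en-1-one | C=C(C)[C@H]1CCC(=O)C(Br)=C1 | intermediate
7 | 2-methyl-1-(2,4,6-trihydroxyphenyl)propan-1-one | CC(C)C(=O)c1c(O)cc(O)cc1O | starting material
8 | potassium (S)-2-bromo-4-(prop-1-en-2-yl)cyclohex-1-en-1-olate | C=C(C)[C@H]1CCC([O-])=C(Br)C1.[K+] | intermediate
9 | (4S)-2-bromo-4-(prop-1-en-2-yl)cyclohexan-1-one, both C2 epimers | C=C(C)[C@H]1CCC(=O)C(Br)C1 | intermediate
10 | (2R,4S)-2-[2,4,6-trihydroxy-3-(2-methylpropanoyl)phenyl]-4-(prop-1-en-2-yl)cyclohexan-1-one | C=C(C)[C@H]1CCC(=O)[C@@H](c2c(O)cc(O)c(C(=O)C(C)C)c2O)C1 | intermediate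
11 | 1-bromo-3-methylbut-2-ene | CC(C)=CCBr | starting material
12 | (2R,4S)-2-[2,4,6-trihydroxy-3-(3-methylbut-2-enyl)-5-(2-methylpropanoyl)phenyl]-4-(prop-1-en-2-yl)cyclohexan-1-one | C=C(C)[C@H]1CCC(=O)[C@@H](c2c(O)c(CC=C(C)C)c(O)c(C(=O)C(C)C)c2O)C1 | intermediate
13 | 3,5-dihydroxy-2-(2-methylpropanoyl)-6,6-bis(3-methylbut-2-enyl)-4-[(1R,5S)-2-oxo-5-(prop-1-en-2-yl)cyclohexyl]cyclohexa-2,4-dien-1-one | C=C(C)[C@H]1CCC(=O)[C@@H](C2=C(O)C(CC=C(C)C)(CC=C(C)C)C(=O)C(C(=O)C(C)C)=C2O)C1 | intermediate
14 | 3,5-dihydroxy-4-[(1R,2R,5S)-2-hydroxy-2-methyl-5-(prop-1-en-2-yl)cyclohexyl]-2-(2-methylpropanoyl)-6,6-bis(3-methylbut-2-enyl)cyclohexa-2,4-dien-1-one | C=C(C)[C@H]1CC[C@@](C)(O)[C@@H](C2=C(O)C(CC=C(C)C)(CC=C(C)C)C(=O)C(C(=O)C(C)C)=C2O)C1 | target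

Total step count: 5. Longest linear sequence: 5 steps (1 to 14).

Steps most likely to fail

Step 3. The ambident phenolate may attack through oxygen instead of carbon. The bromoketone may also ionise to a symmetric oxyallyl cation, which would erode the enantiopurity carried by C4. The fallback replaces the SN2 union by a Friedel–Crafts alkylation with an α-acyl thionium ion. It sets out from 9, obtained by quenching enolate 8 with acetic acid at −78 °C and isolating.
- NaSPh in THF displaces bromide to give (4S)-2-(phenylsulfanyl)-4-(prop-1-en-2-yl)cyclohexan-1-one F1.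
- N-Chlorosuccinimide in CCl4 chlorinates the sulfur-bearing carbon to give the α-chloro sulfide F2.
- ZnCl2 in CH2Cl2 ionises F2 in the presence of 7, and the arene attacks C2 to give the α-aryl α-sulfanyl ketone F3.
- Zn in acetic acid removes the sulfanyl group reductively through the enolate, which returns the route to 10.

Step 2. The carbene may add to the isopropenyl double bond, or tert-butoxide may cleave the silyl enol ether before cyclopropanation. The fallback swaps the cationic halocarbene expansion for a zinc-carbenoid and radical expansion. It sets out from 4.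
- Simmons–Smith cyclopropanation (Et2Zn, CH2I2, Et2O, 0 °C) gives 4-(prop-1-en-2-yl)-1-(trimethylsilyloxy)bicyclo[3.1.0]hexane F4.
- FeCl3 in DMF at 0 °C oxidises F4 to the cyclopropyloxy radical, whose internal bond breaks to the secondary β-keto radical. Chlorine transfer then gives 3-chloro-4-(prop-1-en-2-yl)cyclohexan-1-one F5.
- NaOAc in MeOH eliminates HCl to give (S)-4-(prop-1-en-2-yl)cyclohex-2-en-1-one F6.
- 1,4-Hydrosilylation (Et3SiH, RhCl(PPh3)3) gives the regiodefined triethylsilyl enol ether F7.
- N-Bromosuccinimide converts F7 into 9, where the route is rejoined.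

Step 5. The hindered ketone may be enolised, it may close to a hemiketal alkoxide with the neighbouring enolate oxygen, or facial selectivity may be poor. The fallback builds the carbinol by methylene transfer and hydride opening instead of methyl addition. It sets out from 13.
- Dimethylsulfoxonium methylide (Me3S(O)I, NaH, DMSO, excess) adds reversibly and closes from the equatorial side (Corey–Chaykovsky reaction). This gives the spiro-epoxide F8 with axial oxygen.
- Li[HBEt3] in THF opens F8 at its CH2 terminus to give 14.

Further compounds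
F1 | step 3 | (4S)-2-(phenylsulfanyl)-4-(prop-1-en-2-yl)cyclohexan-1-one | C=C(C)[C@H]1CCC(=O)C(Sc2ccccc2)C1
F2 | step 3 | (4S)-2-chloro-2-(phenylsulfanyl)-4-(prop-1-en-2-yl)cyclohexan-1-one | C=C(C)[C@H]1CCC(=O)C(Cl)(Sc2ccccc2)C1
F3 | step 3 | (4S)-2-(phenylsulfanyl)-2-[2,4,6-trihydroxy-3-(2-methylpropanoyl)phenyl]-4-(prop-1-en-2-yl)cyclohexan-1-one | C=C(C)[C@H]1CCC(=O)C(Sc2ccccc2)(c2c(O)cc(O)c(C(=O)C(C)C)c2O)C1
F4 | step 2 | 4-(prop-1-en-2-yl)-1-(trimethylsilyloxy)bicyclo[3.1.0]hexane, CH2 bridge anti to isopropenyl | C=C(C)[C@H]1CC[C@]2(O[Si](C)(C)C)C[C@H]12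
F5 | step 2 | 3-chloro-4-(prop-1-en-2-yl)cyclohexan-1-one, C4 as in 4 | C=C(C)[C@H]1CCC(=O)CC1Cl
F6 | step 2 | (S)-4-(prop-1-en-2-yl)cyclohex-2-en-1-one | C=C(C)[C@H]1CCC(=O)C=C1
F7 | step 2 | (S)-triethyl{[4-(prop-1-en-2-yl)cyclohex-1-en-1-yl]oxy}silane | C=C(C)[C@H]1CCC(O[Si](CC)(CC)CC)=CC1
F8 | step 5 | spiro-epoxide of 13 at the cyclohexanone carbon, oxygen axial | C=C(C)[C@H]1CC[C@]2(CO2)[C@@H](C3=C(O)C(CC=C(C)C)(CC=C(C)C)C(=O)C(C(=O)C(C)C)=C3O)C1
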